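The runs are simulated for substances that don't exist; scatter was added.

- I choose between running hot and running cold by one constant: the ageing constant k of D → G, taken as first order in cD.

| setting | alpha | gamma | theta | amber | violet |
|---|---|---|---|---|---|
| E | 0.20 M (fed, over 1.0 h) | 0.20 M (fed, over 1.0 h) | 0.30 M (fed, over 1.0 h) | 0.20 M (fed, over 1.0 h) | 0.20 M (fed, over 1.0 h) |
| L | 0.0050 M | 0.020 M | 0.010 M | 0.0100 M | 0.0100 M |
| X | 3.1 mol% | 3.1 mol% | 3.1 mol% | 3.1 mol% | 3.1 mol% |
| temperature | 58 °C | 74 °C | 58 °C | 80 °C | 50 °C |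
| remark | run made earlier | run made earlier | run made earlier |  |  |
| time |  |  |  | 2.5 h | 2.5 h |

| run | time / h | D / % | G / % | E / % |
|---|---|---|---|---|
| alpha | 2.00 | 5 | 1 | 91 |
| alpha | 4.00 | 7 | 1 | 89 |
| alpha | 6.00 | 9 | 0 | 84 |
| alpha | 8.00 | 17 | 1 | 75 |
| gamma | 0.667 | 4 | 0 | 53 |
| gamma | 1.33 | 10 | 2 | 80 |
| gamma | 2.00 | 16 | 1 | 67 |
| gamma | 2.50 | 21 | 4 | 57 |
| gamma | 3.00 | 26 | 8 | 60 |
| theta | 2.00 | 6 | 0 | 89 |
| theta | 4.00 | 8 | 0 | 83 |
| theta | 6.00 | 12 | 0 | 82 |
| theta | 8.00 | 20 | 4 | 77 |

(each reading ± 2 percentage points)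

* the flask that comes out highest in share of D in all that became D or G, or "all alike" when all lie within 1.5 percentage points (amber / violet / all alike)
* share of D in all that became D or G, amber
* share of D in all that became D or G, violet

- percentages count the whole charge, also what has not yet gone in

- In gamma, D climbs steadily from 4 % at 0.667 h to 26 % at 3.00 h, so I freeze the making of D plus G at a steady pace.
- If that making lasts an ageing time τ, the share of D is S = (1 − e^(−kτ))/(kτ), and G/D runs near kτ divided by two while kτ is small.
- Gamma's last reading gives 0.205 h⁻¹ at 74 °C, though its G of 8 % carries a scatter of 2 percentage points.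
- The last readings of alpha and theta, pooled, give 0.0338 h⁻¹ at 58 °C, again a figure read through the same scatter.
- A straight line of ln k against temperature carries this to my estimate of the ageing constant of amber, 0.403 h⁻¹.
- Bound from below for amber, at this estimated k: if making starts at once, τ is 2.5 h, and S is 63.0 %.
- Bound from above for amber, at the same k: if making starts when the feed ends, τ is 1.50 h, and S is 75.0 %.
- Gamma's first reading shows D of 4 % at 0.667 h, before its feed ends, so I doubt that late start. The line through gamma's first and last D readings runs back to a lag of 0.243 h; I carry that lag from 74 °C over to amber as an assumption, which tightens amber's upper figure to 65.6 %.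
- For violet the same line gives 0.0137 h⁻¹ and, with making from the start, S of 98.3 %, higher than amber's loose bound, so I choose violet.
- The forecast also picks violet, with violet at 95 % (88 % to 99 %) and amber at 83 % (74 % to 90 %), saying “I expect about 30% D and G/D about 0.2”, which puts amber above my bracket.
- The flask gives 64.5 % for amber, inside my tightened bracket, and 98.2 % for violet, so violet comes out highest.

    E + X → Z (k = 5.00 L mol⁻¹ min⁻¹, Ea = 64.0 kJ mol⁻¹)
    D ⇌ G (K = 30.0, k = 0.00700 min⁻¹, Ea = 101 kJ mol⁻¹, ΔH = −21.0 kJ mol⁻¹)
    E + L → Q (k = 0.620 L mol⁻¹ min⁻¹, Ea = 79.0 kJ mol⁻¹)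
    Z → X + D (k = 0.130 min⁻¹, Ea = 101 kJ mol⁻¹)
    (constants at 80 °C)

- In amber, E + L → Q ran while L lasted, L standing at 5.34 % of its charge and Q at 4.73 % of the E charged at 1.00 h, and Z → X + D ran with Z as the resting state, 85.4 % of the catalyst then and 78.6 % at 2.50 h. D → G ran behind it, with 24 % of its turnover up to 2.50 h done at 1.25 h. Over the second half of amber's time, 0.403 h⁻¹ on a mean D of 22.9 % comes to 11.6 % of G, and G rose by 12 points. The same constant and lag give S of 78.5 % for the amber flask read instead at 1.5 h, which stands at 77.5 %.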